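Assumption (a remark on the chemistry): the ynol ether formation in step 8 is taken as a new extension of known haloalkyne substitution chemistry, and allyl propiolate 5 is taken as a purchasable starting material.

## Analysis of the target

The target is a depsidone: two benzene rings joined by an ester and by an ether, which together close a seven-membered ring C. Ring A is numbered as a benzoate (C1 carries the carboxyl carbon) and ring B as the arene of a chroman-4-one (O1, C2 … C8a), since it is fused to a 2,2-dimethylpyran-4-one. There is no stereocentre, so the whole problem is substitution pattern and order of events.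

Ring A carries, in sequence, the carboxyl (C1), the diaryl ether oxygen (C2), a formyl group (C3), a hydroxyl (C4), hydrogen (C5) and methyl (C6). Ring B is hexasubstituted and has three neighbouring oxygens of different fate: O6 is acylated, O7 is arylated and O8 is free.

Sensitive groups:
- the aryl ester of ring C, which bases and nucleophiles open;
- the salicylaldehyde unit on ring A;
- the chromanone, which can open by retro-oxa-Michael reaction;
- the electron-rich phenols.

Two things make the synthesis hard. The diaryl ether links two rings that are each substituted on both sides of the ether carbon, a poor case for a copper-mediated coupling. The contiguous C1–C4 pattern of ring A is also awkward to set by stepwise aromatic substitution.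

The strategy rests on one feature: C3, C4, C5 and C6 of ring A, with their formyl, oxygen, hydrogen and methyl substituents, are C3–C6 of the 3-formyl-4-oxy-6-methyl-2-pyrone 4. Only C1 and C2 are then missing, and they carry exactly the carboxyl and the aryloxy group of the 3-aryloxypropiolate 15.

## Retrosynthetic reasoning

**21 to 20.** The two free phenols (O4 on ring A, O8 on ring B) are unmasked last from the bis(methyl ether) 20. A free hydroxyl next to the formyl group, or next to O7, would interfere with the lactonisation and with the alkyne chemistry. The two methyl groups cost nothing, since one comes with the quinone 7 and the other is put on when 4 is made.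

**20 to 19.** Ring C is opened at the ester bond between the ring A carboxyl and O6. This is the most base-labile bond of the target, so it is formed late. In 19 only one phenol is free, so the closure is unambiguous, and the diaryl ether already holds acid and phenol close together.

**19 to 18 to 17.** The acid and the O6 phenol are carried as an allyl ester and a methoxymethyl ether. The first is removed under neutral conditions with zerovalent palladium and the second with aqueous acid. Both are orthogonal to the methyl ethers and survive heating.

**17 to 15 + 4 (key disconnection).** Ring A is cut at C2–C3 and C1–C6. Forward, the pyrone 4 and the alkyne 15 must combine in a (4+2) cycloaddition with one defined orientation and then lose the lactone bridge by decarboxylative cycloreversion. Cutting here removes the need to couple two hindered arenes through oxygen. It also places all six ring A substituents in one step, because the diaryl ether oxygen is already attached to the alkyne.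

**15 to 13 + 6.** The bond between O7 and the alkyne carbon is cut. Forward, the phenoxide of 13 has to substitute the halide of 6 at an sp carbon by addition–elimination. The bromoalkyne 6 comes in one step from allyl propiolate 5.

**13 to 12 to 11.** O7 must be the only free phenol. In 12 the O7 methyl ether is para to the C4 ketone and lies between two other oxygens, so a soft nucleophile should cleave it in preference to the O8 methyl ether, which is meta to the ketone. O6, the only phenol of 11, is protected beforehand.

**11 to 8 + 9, 8 to 7.** The pyranone is cut at C4–C4a and O1–C2. The hydroquinone 8, from reduction of the quinone 7, has a single unsubstituted ring carbon, flanked by a hydroxyl and the methyl group. Acylation by 9 can only occur there, and only the adjacent hydroxyl can then close onto the enone. All three ring B oxygens and the C5 methyl are thus bought with 7.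

**4 to 3 to 1.** The pyrone diene is traced to the hydroxypyrone 1 by chloroformylation at C3/C4 (giving 3) and exchange of the vinylogous acid chloride for a methoxy group.

## Alternatives that were turned down

**Alternative 1: cyclobutenone ring expansion for ring B.**
- Disconnection: ring B is cut at C4a–C8a and traced to the 4-alkenylcyclobutenone A1, the MOM-protected adduct of an alkenyllithium with a squaric ester.
- Key step: heating A1 should open the four-membered ring to a dienylketene. A 6π closure then joins the ketene carbon (future C8a) to the alkene terminus (future C4a), and tautomerisation gives the phenol A2.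
- For: every ring B substituent is placed by construction. O6 is born as its MOM ether and the C8a oxygen as the free phenol needed for pyranone closure. The thermolysis is neutral. It also avoids the one ambiguity of step 5 (acylation against alkylation of the hydroquinone), and on that point it is the stronger plan.
- Against: A2 still needs desilylation, oxidation to the enone and oxa-Michael closure to reach 12, and then the same selective O7 demethylation as here. A stereodefined lithiated diene must be made first. The sequence is roughly three times as long as 7 → 12. It also leaves ring A and the hindered diaryl ether, the real difficulties, untouched.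
- Comparison: the chosen strategy spends its construction step on ring A and the ether together, and buys ring B almost ready-made.

**Alternative 2: oxidative para-lactonisation.**
- Disconnection: the ester oxygen–C6 bond of ring C, with C6 still carrying hydrogen. The precursor is the diaryl ether acid A3, whose ring B derives from a symmetrical resorcinol, so either hydroxyl gives the same ether.
- Key step: a trivalent iodine oxidant converts the free phenol of A3 (future C8a–OH) into a phenoxenium species. The carboxylate adds at the para carbon and rearomatisation gives the depsidone A4, which lacks the pyranone ring.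
- For: O6 never has to be carried or protected, ring B shrinks to a trivial building block, and the ether formation has no regiochemical issue. On the ring B side this is shorter than the chosen route.
- Against: the carboxylate reaches the methoxy-bearing ortho carbon (future C8) through the same ring size as the para carbon, which would give a quinone monoketal. The electron-rich diaryl ether and the aldehyde are exposed to an oxidant. The pyranone must then be built on A4 by acylation in strong acid next to the lactone and the aldehyde. Ring A still has to be made as a hexasubstituted halobenzoate and coupled through oxygen.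
- Comparison: the chosen strategy makes ring A and the ether in one operation, installs the pyranone on a simple hydroquinone at the start, and closes ring C by an unambiguous lactonisation.

**Alternative 3: siloxyfuran–ynone cycloaddition.**
- Disconnection: ring B is cut at C5–C6 and C4a–C8a and the pyranone at O1–C2, leading to the siloxyfuran A5 and the cross-conjugated ynone A6.
- Key step: cycloaddition of A5 with the triple bond of A6 should be followed by opening of the oxygen bridge to the arene. Fluoride work-up then lets the C8a phenoxide add to the enone, giving the chromanone A7.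
- For: ring B and the pyranone arise in one pot. O7 is born as a benzyl ether, so A7 needs only MOM protection and hydrogenolysis to reach 13. The thiolate demethylation of step 7 is avoided, and on this point the alternative is the stronger plan.
- Against: A5 is a sensitive, doubly oxygenated siloxyfuran that needs its own multistep preparation. A6 offers a second reactive π bond. The bridge must open in one direction only. As in alternative 1, the effort goes into the ring that 7 supplies nearly complete.
- Comparison: the chosen route reaches 13 in four steps from commercial materials and reserves its one risky construction for ring A and the diaryl ether, which alternative 3 does not address.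

Key step: step 9

## Route

**Step 1**
Reactants: 1 4-hydroxy-6-methyl-2H-pyran-2-one
Product: 3 4-chloro-6-methyl-2-oxo-2H-pyran-3-carbaldehyde, via iminium chloride 2 (not isolated)
Conditions: POCl3, DMF, 0 °C → 50 °C; then ice–water
Reagents that add atoms: N,N-dimethylformamide CN(C)C=O; phosphoryl chloride O=P(Cl)(Cl)Cl; water O
Why: Vilsmeier–Haack chloroformylation: the enolic C3 is formylated and the C4 hydroxyl is exchanged for chloride, as is usual for cyclic 1,3-dicarbonyl enols; aqueous work-up hydrolyses 2 to the aldehyde.

**Step 2**
Reactants: 3 4-chloro-6-methyl-2-oxo-2H-pyran-3-carbaldehyde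
Product: 4 4-methoxy-6-methyl-2-oxo-2H-pyran-3-carbaldehyde
Conditions: NaOMe (1.0 equiv), MeOH, −20 °C → 0 °C
Reagents that add atoms: sodium methoxide C[O-].[Na+]
Why: Addition–elimination at C4 of a vinylogous acid chloride activated by both the formyl and the lactone carbonyl; one equivalent at low temperature should spare the lactone.

**Step 3**
Reactants: 5 allyl propiolate
Product: 6 allyl 3-bromopropiolate
Conditions: NBS, AgNO3 (10 mol %), acetone, rt, dark
Reagents that add atoms: N-bromosuccinimide O=C1CCC(=O)N1Br
Why: Silver-catalysed bromination of a terminal alkyne through the silver acetylide, standard for propiolate esters; the allyl double bond should not react without water or radical initiation.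

**Step 4**
Reactants: 7 2,3-dimethoxy-5-methyl-1,4-benzoquinone
Product: 8 2,3-dimethoxy-5-methylbenzene-1,4-diol
Conditions: Na2S2O4, H2O/EtOAc, rt
Reagents that add atoms: none
Why: Dithionite reduction of a quinone to its hydroquinone; the air-sensitive product is used at once.

**Step 5**
Reactants: 8 2,3-dimethoxy-5-methylbenzene-1,4-diol; 9 3-methylbut-2-enoic acid
Product: 11 6-hydroxy-7,8-dimethoxy-2,2,5-trimethylchroman-4-one, via aryl prenyl ketone 10 (not isolated)
Conditions: P2O5/MeSO3H (Eaton's reagent), 70 °C
Reagents that add atoms: none
Why: Friedel–Crafts acylation at the only unsubstituted ring carbon (ortho to a hydroxyl, para to a methoxy group), then 6-endo oxa-Michael addition of the neighbouring phenol to the enone of 10; the other hydroxyl cannot reach the enone and remains as O6–H.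

**Step 6**
Reactants: 11 6-hydroxy-7,8-dimethoxy-2,2,5-trimethylchroman-4-one
Product: 12 7,8-dimethoxy-6-(methoxymethoxy)-2,2,5-trimethylchroman-4-one
Conditions: MOMCl, iPr2NEt, CH2Cl2, 0 °C → rt
Reagents that add atoms: chloromethyl methyl ether COCCl
Why: Williamson-type O-alkylation of the single phenol; the amine base avoids enolate or ring-opening chemistry of the chromanone.

**Step 7**
Reactants: 12 7,8-dimethoxy-6-(methoxymethoxy)-2,2,5-trimethylchroman-4-one
Product: 13 7-hydroxy-8-methoxy-6-(methoxymethoxy)-2,2,5-trimethylchroman-4-one
Conditions: NaSEt, DMF, 90 °C; then AcOH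
Reagents that add atoms: none
Why: SN2 demethylation by thiolate, expected at O7 because its phenoxide is para to the C4 ketone (a vinylogous carboxylate leaving group) and its methyl group, flanked by two oxygens, is twisted out of the ring plane; O8 is meta to the ketone and the MOM acetal should be inert to thiolate.

**Step 8**
Reactants: 13 7-hydroxy-8-methoxy-6-(methoxymethoxy)-2,2,5-trimethylchroman-4-one; 6 allyl 3-bromopropiolate
Product: 15 allyl 3-{[8-methoxy-6-(methoxymethoxy)-2,2,5-trimethyl-4-oxochroman-7-yl]oxy}prop-2-ynoate, via bromoallenolate adduct 14 (not isolated)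
Conditions: NaH (1.0 equiv), THF, 0 °C; then added to 6 (1.5 equiv), THF, −78 °C → −20 °C
Reagents that add atoms: none
Why: Proposed new method: the sodium phenoxide of 13 should add in Michael fashion to the bromine-bearing β-carbon of 6, and the allenolate 14, which finds no proton source in the aprotic medium, should expel bromide and restore the triple bond, a net substitution at an sp carbon; the closest known reaction types are the addition–elimination substitution of acceptor-substituted 1-haloalkynes by thiolates, amines and alkoxides and the base-mediated oxa-Michael addition of phenols to propiolates; inverse addition to excess 6 at low temperature and the two ortho substituents of the phenoxide are meant to hold back a second addition to 15.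

**Step 9**
Reactants: 15 allyl 3-{[8-methoxy-6-(methoxymethoxy)-2,2,5-trimethyl-4-oxochroman-7-yl]oxy}prop-2-ynoate; 4 4-methoxy-6-methyl-2-oxo-2H-pyran-3-carbaldehyde
Product: 17 allyl 3-formyl-4-methoxy-2-{[8-methoxy-6-(methoxymethoxy)-2,2,5-trimethyl-4-oxochroman-7-yl]oxy}-6-methylbenzoate, via bridged lactone adduct 16 (not isolated)
Conditions: 4 (3 equiv), PhMe, 160 °C, sealed tube
Reagents that add atoms: none
Why: The pyrone 4 reacts as an electron-poor diene through C3=C4–C5=C6 and the ynol ether ester 15 as a polarised 2π partner, in a concerted but asynchronous (4+2) cycloaddition of inverse electron demand. The alkyne carbon next to the ester, the nucleophilic end of the ynol ether, should bond first to the electrophilic C6 of the pyrone, and the oxygen-bearing alkyne carbon then closes onto C3, giving the 2-oxabicyclo[2.2.2]octadienone 16. Cycloreversion of 16 with loss of CO2 forms the benzene ring irreversibly. The closest known reaction type is the thermal pyrone–alkyne Diels–Alder/decarboxylation benzannulation, including the orientation seen when 3-acyl-2-pyrones meet ketene acetals or ynamines, where the donor-bearing carbon ends up beside the acyl-bearing carbon. Ring A is closed by this intermolecular (4+2) cycloaddition (bonds C2–C3 and C1–C6) followed by retro-(4+2) extrusion, and no stereocentre results because both bridgeheads of 16 become aromatic carbons. The step needs head-to-tail regioselectivity, which the matched polarisation of the two partners should secure, and chemoselectivity for the ring diene over the formyl oxadiene and the allyl alkene, which is favoured because only the carbocyclic adduct can leave the equilibrium by losing CO2. Both positions ortho to the aryloxy oxygen are blocked, so the ynol ether has no thermal cyclisation path of its own, and the cheap partner 4 is used in excess.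

**Step 10**
Reactants: 17 allyl 3-formyl-4-methoxy-2-{[8-methoxy-6-(methoxymethoxy)-2,2,5-trimethyl-4-oxochroman-7-yl]oxy}-6-methylbenzoate
Product: 18 3-formyl-4-methoxy-2-{[8-methoxy-6-(methoxymethoxy)-2,2,5-trimethyl-4-oxochroman-7-yl]oxy}-6-methylbenzoic acid
Conditions: Pd(PPh3)4 (5 mol %), morpholine, THF, rt; dilute citric acid work-up
Reagents that add atoms: none
Why: Tsuji–Trost deallylation: zerovalent palladium ionises the allyl ester to a π-allyl complex that morpholine intercepts; the neutral conditions leave the MOM ether, aldehyde, ketone and methyl ethers alone, and steric hindrance of the benzoate is irrelevant because the O–allyl bond is the one broken.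

**Step 11**
Reactants: 18 3-formyl-4-methoxy-2-{[8-methoxy-6-(methoxymethoxy)-2,2,5-trimethyl-4-oxochroman-7-yl]oxy}-6-methylbenzoic acid
Product: 19 3-formyl-2-[(6-hydroxy-8-methoxy-2,2,5-trimethyl-4-oxochroman-7-yl)oxy]-4-methoxy-6-methylbenzoic acid
Conditions: 3 M HCl, THF, 50 °C
Reagents that add atoms: none
Why: Acid hydrolysis of the MOM acetal; no alcohol is present, so the aldehyde is not acetalised, and methyl ethers, diaryl ether and chromanone are stable to aqueous acid.

**Step 12**
Reactants: 19 3-formyl-2-[(6-hydroxy-8-methoxy-2,2,5-trimethyl-4-oxochroman-7-yl)oxy]-4-methoxy-6-methylbenzoic acid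
Product: 20 depsidone bis(methyl ether): the lactone of 19 between its carboxyl and O6 (ring C closed), with methyl ethers at ring A O4 and ring B O8
Conditions: EDC·HCl, DMAP, CH2Cl2 (5 mM), rt
Reagents that add atoms: none
Why: Carbodiimide (Steglich-type) lactonisation, the standard closure of depsidones; the seven-membered ring forms by acyl substitution at the activated carboxyl by the only free phenol, which the diaryl ether holds nearby, and high dilution suppresses oligomers.

**Step 13**
Reactants: 20 depsidone bis(methyl ether)
Product: 21 the target depsidone (ring A: C3 formyl, C4 hydroxyl, C6 methyl; ring B: 8-hydroxy-2,2,5-trimethylchroman-4-one, acylated at O6 and arylated at O7)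
Conditions: BBr3, CH2Cl2, −78 °C → 0 °C; then H2O
Reagents that add atoms: none
Why: Lewis-acid cleavage of aryl methyl ethers; the O4 methyl is activated by chelation of boron between the ether and the ortho formyl oxygen, and the O8 methyl is the central, out-of-plane ether of a 1,2,3-trioxygenated array, so both should cleave at low temperature before the aryl ester or the tertiary pyranone ether is attacked.

## Compound list

1 | 4-hydroxy-6-methyl-2H-pyran-2-one | CC1=CC(O)=CC(=O)O1 | starting material
2 | N-[(4-chloro-6-methyl-2-oxo-2H-pyran-3-yl)methylidene]-N-methylmethanaminium chloride (not isolated) | CC1=CC(Cl)=C(C=[N+](C)C)C(=O)O1.[Cl-] | intermediate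
3 | 4-chloro-6-methyl-2-oxo-2H-pyran-3-carbaldehyde | CC1=CC(Cl)=C(C=O)C(=O)O1 | intermediate
4 | 4-methoxy-6-methyl-2-oxo-2H-pyran-3-carbaldehyde | COC1=C(C=O)C(=O)OC(C)=C1 | intermediate
5 | allyl propiolate (prop-2-en-1-yl prop-2-ynoate) | C#CC(=O)OCC=C | starting material
6 | allyl 3-bromopropiolate | BrC#CC(=O)OCC=C | intermediate
7 | 2,3-dimethoxy-5-methyl-1,4-benzoquinone | CC1=CC(=O)C(OC)=C(OC)C1=O | starting material
8 | 2,3-dimethoxy-5-methylbenzene-1,4-diol | Cc1cc(O)c(OC)c(OC)c1O | intermediate
9 | 3-methylbut-2-enoic acid | CC(C)=CC(=O)O | starting material
10 | 1-(2,5-dihydroxy-3,4-dimethoxy-6-methylphenyl)-3-methylbut-2-en-1-one (not isolated) | Cc1c(C(=O)C=C(C)C)c(O)c(OC)c(OC)c1O | intermediate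
11 | 6-hydroxy-7,8-dimethoxy-2,2,5-trimethylchroman-4-one | Cc1c(O)c(OC)c(OC)c2c1C(=O)CC(C)(C)O2 | intermediate
12 | 7,8-dimethoxy-6-(methoxymethoxy)-2,2,5-trimethylchroman-4-one | Cc1c(OCOC)c(OC)c(OC)c2c1C(=O)CC(C)(C)O2 | intermediate
13 | 7-hydroxy-8-methoxy-6-(methoxymethoxy)-2,2,5-trimethylchroman-4-one | Cc1c(OCOC)c(O)c(OC)c2c1C(=O)CC(C)(C)O2 | intermediate
14 | sodium 1-(allyloxy)-3-bromo-3-{[8-methoxy-6-(methoxymethoxy)-2,2,5-trimethyl-4-oxochroman-7-yl]oxy}propa-1,2-dien-1-olate (not isolated) | C=CCOC([O-])=C=C(Br)Oc1c(OCOC)c(C)c2c(c1OC)OC(C)(C)CC2=O.[Na+] | intermediate
15 | allyl 3-{[8-methoxy-6-(methoxymethoxy)-2,2,5-trimethyl-4-oxochroman-7-yl]oxy}prop-2-ynoate | C=CCOC(=O)C#COc1c(OCOC)c(C)c2c(c1OC)OC(C)(C)CC2=O | intermediate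
16 | allyl 4-formyl-8-methoxy-5-{[8-methoxy-6-(methoxymethoxy)-2,2,5-trimethyl-4-oxochroman-7-yl]oxy}-1-methyl-3-oxo-2-oxabicyclo[2.2.2]octa-5,7-diene-6-carboxylate (racemic, not isolated) | C=CCOC(=O)C1=C(Oc2c(OCOC)c(C)c3c(c2OC)OC(C)(C)CC3=O)C2(C=O)C(=O)OC1(C)C=C2OC | intermediate
17 | allyl 3-formyl-4-methoxy-2-{[8-methoxy-6-(methoxymethoxy)-2,2,5-trimethyl-4-oxochroman-7-yl]oxy}-6-methylbenzoate | Cc1cc(OC)c(C=O)c(Oc2c(OCOC)c(C)c3c(c2OC)OC(C)(C)CC3=O)c1C(=O)OCC=C | intermediate
18 | 3-formyl-4-methoxy-2-{[8-methoxy-6-(methoxymethoxy)-2,2,5-trimethyl-4-oxochroman-7-yl]oxy}-6-methylbenzoic acid | Cc1cc(OC)c(C=O)c(Oc2c(OCOC)c(C)c3c(c2OC)OC(C)(C)CC3=O)c1C(=O)O | intermediate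
19 | 3-formyl-2-[(6-hydroxy-8-methoxy-2,2,5-trimethyl-4-oxochroman-7-yl)oxy]-4-methoxy-6-methylbenzoic acid | Cc1cc(OC)c(C=O)c(Oc2c(O)c(C)c3c(c2OC)OC(C)(C)CC3=O)c1C(=O)O | intermediate
20 | depsidone bis(methyl ether): lactone of 19 between the ring A carboxyl and ring B O6, methyl ethers at ring A O4 and ring B O8 | Cc1cc(OC)c(C=O)c2c1C(=O)Oc1c(C)c3c(c(OC)c1O2)OC(C)(C)CC3=O | intermediate
21 | target depsidone CNP0271978.0 (no stereocentre) | Cc1cc(O)c(C=O)c2c1C(=O)Oc1c(C)c3c(c(O)c1O2)OC(C)(C)CC3=O | target

## Step count and risk

Total: 13 steps. Longest linear sequence: 10 steps (steps 4 to 13, from quinone 7). The pyrone branch (steps 1 and 2) and the bromoalkyne (step 3) are side branches.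

**Step 8 (ynol ether formation, new method).**
- What may go wrong: the adduct 14 may be protonated instead of losing bromide, stopping at the bromoacrylate stage. A second phenoxide may add to the product and give a ketene acetal. The bromoalkyne may oligomerise under base.
- Fallback (known chemistry, from 13, back at 15):
  - 13 is treated with trichloroethylene (K2CO3, DMF, 70 °C) to give 7-{[(E)-1,2-dichloroethenyl]oxy}-8-methoxy-6-(methoxymethoxy)-2,2,5-trimethylchroman-4-one F1.
  - The next operation needs an alkyllithium, so the ketone is masked. NaBH4 in MeOH gives the racemic chroman-4-ol F2, and Et3SiOTf/2,6-lutidine gives its triethylsilyl ether F3.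
  - n-BuLi (2.2 equiv, THF, −78 °C) eliminates HCl and exchanges the remaining chlorine for lithium. Quenching the lithium aryloxyacetylide with allyl chloroformate gives the silyl-protected ynol ether ester, allyl 3-{[8-methoxy-6-(methoxymethoxy)-2,2,5-trimethyl-4-(triethylsilyloxy)chroman-7-yl]oxy}prop-2-ynoate F4.
  - Buffered fluoride (Bu4NF, AcOH) frees the alcohol, allyl 3-{[4-hydroxy-8-methoxy-6-(methoxymethoxy)-2,2,5-trimethylchroman-7-yl]oxy}prop-2-ynoate F5, and Dess–Martin periodinane oxidation restores the ketone, which is 15.

**Step 9 (key step).**
- What may go wrong: cycloaddition may fail below the decomposition temperature, because both diene termini are fully substituted and the push–pull alkyne is a sluggish 2π partner. A hetero-Diels–Alder reaction through the formyl oxadiene may compete. The ynol ether may degrade thermally.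
- Fallback (from 13, with 4 and 6, back at 17):
  - The pyrone benzannulation is run with the small, more electrophilic alkyne 6 instead (4 and 6, PhMe, 150 °C). After loss of CO2 this should give allyl 2-bromo-3-formyl-4-methoxy-6-methylbenzoate F6; the orientation is controlled by the ester.
  - The diaryl ether is then made afterwards from 13 and F6 by substitution of the bromide, which is activated by the ortho formyl and ortho ester groups. Ullmann-type catalysis helps if needed (CuI, picolinic acid, K3PO4, DMSO, 80 °C). The product is 17.

**Step 7 (selective demethylation).**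
- What may go wrong: cleavage may also occur at O8, or the MOM group may be lost, or the pyranone may open by retro-oxa-Michael reaction under the basic, hot conditions.
- Fallback (from 11, back at 13):
  - AlCl3 in CH2Cl2 cleaves the methyl ether next to the free phenol and para to the ketone, giving 6,7-dihydroxy-8-methoxy-2,2,5-trimethylchroman-4-one F7.
  - The more acidic 7-hydroxyl (para to the ketone) is benzylated selectively (BnBr, 1 equiv, K2CO3, acetone) to 7-(benzyloxy)-6-hydroxy-8-methoxy-2,2,5-trimethylchroman-4-one F8. This is the compound alternative 3 would deliver as A7.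
  - MOMCl/iPr2NEt gives 7-(benzyloxy)-8-methoxy-6-(methoxymethoxy)-2,2,5-trimethylchroman-4-one F9, and hydrogenolysis (H2, Pd/C, EtOAc) gives 13.

**Step 5 (chromanone annulation).**
- What may go wrong: the arene may add in conjugate fashion to the protonated acid (Friedel–Crafts alkylation) and then lactonise, giving a 4,4-dimethyldihydrocoumarin instead of the chromanone. Electron-rich hydroquinones are prone to this when acylation is slow.
- Fallback (from 8, back at 11): Friedel–Crafts acetylation of 8 (AcOH, BF3·OEt2, 90 °C) gives 1-(2,5-dihydroxy-3,4-dimethoxy-6-methylphenyl)ethan-1-one F10. Kabbe condensation with acetone (pyrrolidine, EtOH, reflux) then builds the 2,2-dimethylpyranone by aldol condensation and oxa-Michael closure, giving 11.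

**Step 13 (final demethylation).**
- What may go wrong: the Lewis acid may cleave the tertiary alkyl aryl ether of the pyranone (ring opening) or the ring C ester before the hindered O8 methyl is gone.
- Fallback (from 20, back at 21):
  - Ring opening is accepted. Excess BBr3 at rt completes both demethylations and should give, after work-up, the ring-opened enone F11 (the target with the O1–C2 bond cleaved: phenol at C8a, 3-methylbut-2-enoyl group at C4a).
  - NaOAc in EtOH then recloses the pyranone by oxa-Michael addition to give 21. Only the C8a phenol is ortho to the enone, so the closure is unambiguous.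

## Further compounds

F1 | step 8 | 7-{[(E)-1,2-dichloroethenyl]oxy}-8-methoxy-6-(methoxymethoxy)-2,2,5-trimethylchroman-4-one | Cl/C=C(/Cl)Oc1c(OCOC)c(C)c2c(c1OC)OC(C)(C)CC2=O
F2 | step 8 | 7-{[(E)-1,2-dichloroethenyl]oxy}-8-methoxy-6-(methoxymethoxy)-2,2,5-trimethylchroman-4-ol (racemic) | Cl/C=C(/Cl)Oc1c(OCOC)c(C)c2c(c1OC)OC(C)(C)CC2O
F3 | step 8 | triethylsilyl ether of F2 (racemic) | Cl/C=C(/Cl)Oc1c(OCOC)c(C)c2c(c1OC)OC(C)(C)CC2O[Si](CC)(CC)CC
F4 | step 8 | allyl 3-{[8-methoxy-6-(methoxymethoxy)-2,2,5-trimethyl-4-(triethylsilyloxy)chroman-7-yl]oxy}prop-2-ynoate (racemic) | C=CCOC(=O)C#COc1c(OCOC)c(C)c2c(c1OC)OC(C)(C)CC2O[Si](CC)(CC)CC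
F5 | step 8 | allyl 3-{[4-hydroxy-8-methoxy-6-(methoxymethoxy)-2,2,5-trimethylchroman-7-yl]oxy}prop-2-ynoate (racemic) | C=CCOC(=O)C#COc1c(OCOC)c(C)c2c(c1OC)OC(C)(C)CC2O
F6 | step 9 | allyl 2-bromo-3-formyl-4-methoxy-6-methylbenzoate | Cc1cc(OC)c(C=O)c(Br)c1C(=O)OCC=C
F7 | step 7 | 6,7-dihydroxy-8-methoxy-2,2,5-trimethylchroman-4-one | Cc1c(O)c(O)c(OC)c2c1C(=O)CC(C)(C)O2
F8 | step 7 | 7-(benzyloxy)-6-hydroxy-8-methoxy-2,2,5-trimethylchroman-4-one | Cc1c(O)c(OCc3ccccc3)c(OC)c2c1C(=O)CC(C)(C)O2
F9 | step 7 | 7-(benzyloxy)-8-methoxy-6-(methoxymethoxy)-2,2,5-trimethylchroman-4-one | Cc1c(OCOC)c(OCc3ccccc3)c(OC)c2c1C(=O)CC(C)(C)O2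
F10 | step 5 | 1-(2,5-dihydroxy-3,4-dimethoxy-6-methylphenyl)ethan-1-one | CC(=O)c1c(C)c(O)c(OC)c(OC)c1O
F11 | step 13 | ring-opened enone of the target (phenol at C8a, 3-methylbut-2-enoyl at C4a, free hydroxyls at ring A O4 and ring B O8) | Cc1cc(O)c(C=O)c2c1C(=O)Oc1c(C)c(C(=O)C=C(C)C)c(O)c(O)c1O2
A1 | alternative 1 | 4-[(2E)-4-(tert-butyldimethylsilyloxy)-6-methylhepta-2,5-dien-2-yl]-2,3-dimethoxy-4-(methoxymethoxy)cyclobut-2-en-1-one (mixture of diastereomers) | COCOC1(/C(C)=C/C(O[Si](C)(C)C(C)(C)C)C=C(C)C)C(OC)=C(OC)C1=O
A2 | alternative 1 | 2-[1-(tert-butyldimethylsilyloxy)-3-methylbut-2-en-1-yl]-5,6-dimethoxy-4-(methoxymethoxy)-3-methylphenol (racemic) | COCOc1c(C)c(C(O[Si](C)(C)C(C)(C)C)C=C(C)C)c(O)c(OC)c1OC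
A3 | alternative 2 | 3-formyl-2-(3-hydroxy-2-methoxy-5-methylphenoxy)-4-methoxy-6-methylbenzoic acid | Cc1cc(O)c(OC)c(Oc2c(C=O)c(OC)cc(C)c2C(=O)O)c1
A4 | alternative 2 | depsidone lacking the pyranone ring, free phenol at the future C8a, methyl ethers at ring A O4 and the future O8 | Cc1cc(OC)c(C=O)c2c1C(=O)Oc1c(C)cc(O)c(OC)c1O2
A5 | alternative 3 | {[4-(benzyloxy)-3-methoxyfuran-2-yl]oxy}(tert-butyl)dimethylsilane | COc1c(OCc2ccccc2)coc1O[Si](C)(C)C(C)(C)C
A6 | alternative 3 | 6-methylhept-5-en-2-yn-4-one | CC#CC(=O)C=C(C)C
A7 | alternative 3 | 7-(benzyloxy)-6-hydroxy-8-methoxy-2,2,5-trimethylchroman-4-one | Cc1c(O)c(OCc2ccccc2)c(OC)c2c1C(=O)CC(C)(C)O2
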